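**Retrosynthetic overview**
1. The target is disconnected at the diaryl ether by a Smiles rearrangement (ArCO–O–Ar′ → Ar(CO2H)–O–Ar′) of a hydroxy-depside: the ester of a ring-A salicylic acid with a ring-B catechol aldehyde, joined without protecting groups.
2. The ring-B catechol aldehyde comes from mono-Dakin oxidation of the C2v-symmetric 2-hydroxy-5-methylisophthalaldehyde (the symmetry-breaking key step), itself made from p-cresol by double Duff formylation.
3. The ring-A acid comes from ortho-lithiation/CO2 between OMe and a protected OH, after O-methylation of an (R)-benzylic alcohol set by catalytic asymmetric i-BuMgBr addition to 4-hydroxy-2-methoxybenzaldehyde (the only stereocentre).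
4. Ring order: both benzene rings are bought intact; the only ring formed is the transient spiro-1,3-dioxinone of the Smiles step.

Assumption: the stereocentre in the SMILES is read as (R); the acetal carbon of the 1-ethoxyethyl group in 7 and 10–13 is an uncontrolled ~1:1 epimer mixture that is removed in step 6.

**Step 1**
Reactants: 1 p-cresol
Product: 3 2-hydroxy-5-methylisophthalaldehyde, via bis-aldimine 2 (not isolated)
Conditions: hexamethylenetetramine (4 equiv), TFA, reflux, 24 h; then 4 M aq. HCl, rt
Reagents that add atoms: hexamethylenetetramine C1N2CN3CN1CN(C2)C3; water O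
Why: Duff reaction, in which the phenol is aminomethylated at both free ortho positions (para is blocked by CH3), the benzylamines are dehydrogenated by iminium hydride transfer and the imines are hydrolysed to the symmetric dialdehyde.

**Step 2**
Reactants: 3 2-hydroxy-5-methylisophthalaldehyde
Product: 5 2,3-dihydroxy-5-methylbenzaldehyde, via aryl formate 4 (not isolated)
Conditions: 30% aq. H2O2 (1.0 equiv, slow addition), NaOH (2 equiv), H2O/THF, 0 °C→rt, N2; then 1 M HCl to pH 3
Reagents that add atoms: hydrogen peroxide OO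
Why: Dakin oxidation (hydroperoxide adds to one CHO of the phenoxide, the aryl group migrates to oxygen and the formate is saponified in situ), run with one equivalent of oxidant so that only one of the two equivalent CHO groups is converted, the catecholate product having a more electron-rich and less electrophilic remaining CHO, which breaks the mirror symmetry of 3 and delivers ring B with OH, OH and CHO already in place.

**Step 3**
Reactants: 6 4-hydroxy-2-methoxybenzaldehyde
Product: 7 4-(1-ethoxyethoxy)-2-methoxybenzaldehyde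
Conditions: ethyl vinyl ether (3 equiv), PPTS (5 mol %), CH2Cl2, rt; Et3N quench
Reagents that add atoms: ethyl vinyl ether C=COCC
Why: acid-catalysed addition of the phenol to the enol ether (acetal protection) gives a base-stable, metalation-directing and very acid-labile ether.

**Step 4**
Reactants: 7 4-(1-ethoxyethoxy)-2-methoxybenzaldehyde; 8 isobutylmagnesium bromide
Product: 10 (1R)-1-[4-(1-ethoxyethoxy)-2-methoxyphenyl]-3-methylbutan-1-ol, via isobutyltitanium triisopropoxide 9 (not isolated)
Conditions: 8 (2 equiv)/bis[2-(dimethylamino)ethyl] ether (2 equiv), Ti(OiPr)4 (3.5 equiv), (R)-BINOL (15 mol %), MTBE–toluene, 0 °C; aq. Rochelle salt/NaHCO3 work-up, Et3N-deactivated silica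
Reagents that add atoms: none
Why: catalytic asymmetric Grignard addition through a Ti–BINOLate complex, in which the alkyl group of the in situ alkyltitanium is delivered within the (R)-BINOLate–Ti assembly to the Re face of the aldehyde (the sense known for Ti–BINOLate alkylations of ArCHO) to set the (R) carbinol centre while the diamine ether suppresses the racemic background.

**Step 5**
Reactants: 10 (1R)-1-[4-(1-ethoxyethoxy)-2-methoxyphenyl]-3-methylbutan-1-ol
Product: 11 4-(1-ethoxyethoxy)-2-methoxy-1-[(1R)-1-methoxy-3-methylbutyl]benzene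
Conditions: NaH (1.5 equiv), MeI (3 equiv), THF, 0 °C→rt
Reagents that add atoms: iodomethane CI
Why: Williamson etherification of the sodium alkoxide, which breaks no bond at the stereocentre and so retains (R).

**Step 6**
Reactants: 11 4-(1-ethoxyethoxy)-2-methoxy-1-[(1R)-1-methoxy-3-methylbutyl]benzene
Product: 14 6-hydroxy-2-methoxy-3-[(1R)-1-methoxy-3-methylbutyl]benzoic acid, via aryllithium 12 (not isolated), via acetal-protected acid 13 (not isolated)
Conditions: n-BuLi (1.2 equiv), THF, −20→0 °C, 1 h; CO2 (g), −78 °C→rt; H2O, 1 M HCl to pH 3, THF/H2O, 0 °C→rt, 1 h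
Reagents that add atoms: carbon dioxide O=C=O
Why: directed ortho-metalation at the C–H flanked by OMe and the acetal oxygen (cooperative directing groups) followed by carboxylation, after which the acetal ortho to the new CO2H hydrolyses at pH 3 by intramolecular general-acid catalysis, while the hindered benzylic C–H is kinetically far less acidic and the benzylic ether does not ionise at this pH, so the stereocentre is untouched.

**Step 7**
Reactants: 14 6-hydroxy-2-methoxy-3-[(1R)-1-methoxy-3-methylbutyl]benzoic acid; 5 2,3-dihydroxy-5-methylbenzaldehyde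
Product: 15 3-formyl-2-hydroxy-5-methylphenyl 6-hydroxy-2-methoxy-3-[(1R)-1-methoxy-3-methylbutyl]benzoate
Conditions: DCC (1.1 equiv), DMAP (10 mol %), 5 (1.3 equiv), CH2Cl2, 0 °C→rt
Reagents that add atoms: none
Why: Steglich esterification under neutral conditions acylates the non-chelated 3-OH of 5 while the hydrogen-bonded OH groups ortho to C=O in both partners stay free, and any 2-O-acyl isomer formed is equally productive in step 8.

**Step 8**
Reactants: 15 3-formyl-2-hydroxy-5-methylphenyl 6-hydroxy-2-methoxy-3-[(1R)-1-methoxy-3-methylbutyl]benzoate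
Product: 18 6-(2-formyl-6-hydroxy-4-methylphenoxy)-2-methoxy-3-[(1R)-1-methoxy-3-methylbutyl]benzoic acid, via acyl-shifted depside 16 (not isolated), via spiro Meisenheimer adduct 17 (not isolated)
Conditions: K2CO3 (1.5 equiv), dry DMSO, rt→45 °C, N2; then cold 0.5 M HCl to pH 3–4
Reagents that add atoms: none
Why: base-mediated 1,2-acyl shift between the catechol oxygens followed by Smiles rearrangement (intramolecular SNAr), in which the ring-A phenoxide attacks the ester-bearing ipso carbon that is activated only in the 2-O-acyl isomer (ortho to CHO) and irreversible expulsion of the carboxylate gives the diaryl ether with CO2H, OH and CHO free and the remote (R) centre uninvolved.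

**Compound list**
1 | p-cresol | Cc1ccc(O)cc1 | starting material
2 | 2,6-bis(iminomethyl)-4-methylphenol (Duff iminium stage drawn in its simplest form) | Cc1cc(C=N)c(O)c(C=N)c1 | intermediate
3 | 2-hydroxy-5-methylisophthalaldehyde | Cc1cc(C=O)c(O)c(C=O)c1 | intermediate
4 | 3-formyl-2-hydroxy-5-methylphenyl formate | Cc1cc(C=O)c(O)c(OC=O)c1 | intermediate
5 | 2,3-dihydroxy-5-methylbenzaldehyde | Cc1cc(O)c(O)c(C=O)c1 | intermediate
6 | 4-hydroxy-2-methoxybenzaldehyde | COc1cc(O)ccc1C=O | starting material
7 | 4-(1-ethoxyethoxy)-2-methoxybenzaldehyde (acetal carbon racemic) | CCOC(C)Oc1ccc(C=O)c(OC)c1 | intermediate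
8 | isobutylmagnesium bromide | CC(C)C[Mg]Br | starting material
9 | isobutyltitanium triisopropoxide | CC(C)C[Ti](OC(C)C)(OC(C)C)OC(C)C | intermediate
10 | (1R)-1-[4-(1-ethoxyethoxy)-2-methoxyphenyl]-3-methylbutan-1-ol (acetal epimers) | CCOC(C)Oc1ccc([C@@H](CC(C)C)O)c(OC)c1 | intermediate
11 | 4-(1-ethoxyethoxy)-2-methoxy-1-[(1R)-1-methoxy-3-methylbutyl]benzene (acetal epimers) | CCOC(C)Oc1ccc([C@@H](CC(C)C)OC)c(OC)c1 | intermediate
12 | {6-(1-ethoxyethoxy)-2-methoxy-3-[(1R)-1-methoxy-3-methylbutyl]phenyl}lithium | CCOC(C)Oc1ccc([C@@H](CC(C)C)OC)c(OC)c1[Li] | intermediate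
13 | 6-(1-ethoxyethoxy)-2-methoxy-3-[(1R)-1-methoxy-3-methylbutyl]benzoic acid | CCOC(C)Oc1ccc([C@@H](CC(C)C)OC)c(OC)c1C(=O)O | intermediate
14 | 6-hydroxy-2-methoxy-3-[(1R)-1-methoxy-3-methylbutyl]benzoic acid | COc1c([C@@H](CC(C)C)OC)ccc(O)c1C(=O)O | intermediate
15 | 3-formyl-2-hydroxy-5-methylphenyl 6-hydroxy-2-methoxy-3-[(1R)-1-methoxy-3-methylbutyl]benzoate | COc1c([C@@H](CC(C)C)OC)ccc(O)c1C(=O)Oc1cc(C)cc(C=O)c1O | intermediate
16 | 2-formyl-6-hydroxy-4-methylphenyl 6-hydroxy-2-methoxy-3-[(1R)-1-methoxy-3-methylbutyl]benzoate | COc1c([C@@H](CC(C)C)OC)ccc(O)c1C(=O)Oc1c(O)cc(C)cc1C=O | intermediate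
17 | potassium salt of the spiro Meisenheimer adduct (1,3-benzodioxin-4-one spiro-fused at C2 to dearomatised ring B; spiro carbon configuration undefined) | COc1c([C@@H](CC(C)C)OC)ccc2OC3(OC(=O)c12)C(=C[O-])C=C(C)C=C3O.[K+] | intermediate
18 | 6-(2-formyl-6-hydroxy-4-methylphenoxy)-2-methoxy-3-[(1R)-1-methoxy-3-methylbutyl]benzoic acid | COc1c([C@@H](CC(C)C)OC)ccc(Oc2c(O)cc(C)cc2C=O)c1C(=O)O | target

**Step count and risks**
Total steps: 8. Longest linear sequence: 6 (steps 3–8); steps 1–2 form the second branch.

Most likely to fail: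

- **Step 2 (mono-Dakin).** Over-oxidation to the pyrogallol or catechol degradation could leave little mono product. The fallback sets out from 1 and comes back at 5, and avoids any symmetric intermediate. Ortho-formylation of 1 (MgCl2, Et3N, paraformaldehyde, MeCN, reflux) gives 2-hydroxy-5-methylbenzaldehyde F1. Bromination at the only free ortho position (Br2, NaOAc, AcOH) gives 3-bromo-2-hydroxy-5-methylbenzaldehyde F2. Copper-mediated hydroxylation (Cu powder, aq. NaOH, reflux, N2, then acid) replaces Br by OH and gives 5.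

- **Step 4 (enantioselectivity with an ortho-methoxy aldehyde).** The fallback sets out from 7 and comes back at 10, replacing the asymmetric C–C bond formation by an asymmetric ketone reduction. Uncatalysed addition of 8 to 7 (THF, −78 °C) gives rac-1-[4-(1-ethoxyethoxy)-2-methoxyphenyl]-3-methylbutan-1-ol F3. MnO2 (CH2Cl2, rt) oxidises it to 1-[4-(1-ethoxyethoxy)-2-methoxyphenyl]-3-methylbutan-1-one F4. (S)-Me-CBS (10 mol %)/BH3·SMe2 (THF, −20 °C) reduces F4, with aryl as the large group, to the (R)-alcohol 10.

- **Step 8 (Smiles rearrangement).** Ring B carries only one activating CHO and a partly ionised ortho OH, so the rearrangement may be slow or lose to ester cleavage. The fallback sets out from 14 (coupled with 3) and comes back at 18, moving the symmetry-breaking oxidation to the end. Esterification of 14 with the symmetric dialdehyde 3 (DCC, DMAP, CH2Cl2) gives 2,6-diformyl-4-methylphenyl 6-hydroxy-2-methoxy-3-[(1R)-1-methoxy-3-methylbutyl]benzoate F5, whose ipso carbon is activated by two ortho formyl groups and has no ring-B hydroxyl. K2CO3/DMSO at rt then gives the Smiles product 6-(2,6-diformyl-4-methylphenoxy)-2-methoxy-3-[(1R)-1-methoxy-3-methylbutyl]benzoic acid F6. Baeyer–Villiger oxidation with mCPBA (1.0 equiv, CH2Cl2, 0 °C) converts one of the two equivalent CHO groups into 6-[2-formyl-6-(formyloxy)-4-methylphenoxy]-2-methoxy-3-[(1R)-1-methoxy-3-methylbutyl]benzoic acid F7, and aqueous NaHCO3/THF hydrolysis of the formate gives 18.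

**Further compounds**
F1 | step 2 | 2-hydroxy-5-methylbenzaldehyde | Cc1ccc(O)c(C=O)c1
F2 | step 2 | 3-bromo-2-hydroxy-5-methylbenzaldehyde | Cc1cc(Br)c(O)c(C=O)c1
F3 | step 4 | rac-1-[4-(1-ethoxyethoxy)-2-methoxyphenyl]-3-methylbutan-1-ol | CCOC(C)Oc1ccc(C(CC(C)C)O)c(OC)c1
F4 | step 4 | 1-[4-(1-ethoxyethoxy)-2-methoxyphenyl]-3-methylbutan-1-one | CCOC(C)Oc1ccc(C(=O)CC(C)C)c(OC)c1
F5 | step 8 | 2,6-diformyl-4-methylphenyl 6-hydroxy-2-methoxy-3-[(1R)-1-methoxy-3-methylbutyl]benzoate | COc1c([C@@H](CC(C)C)OC)ccc(O)c1C(=O)Oc1c(C=O)cc(C)cc1C=O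
F6 | step 8 | 6-(2,6-diformyl-4-methylphenoxy)-2-methoxy-3-[(1R)-1-methoxy-3-methylbutyl]benzoic acid | COc1c([C@@H](CC(C)C)OC)ccc(Oc2c(C=O)cc(C)cc2C=O)c1C(=O)O
F7 | step 8 | 6-[2-formyl-6-(formyloxy)-4-methylphenoxy]-2-methoxy-3-[(1R)-1-methoxy-3-methylbutyl]benzoic acid | COc1c([C@@H](CC(C)C)OC)ccc(Oc2c(OC=O)cc(C)cc2C=O)c1C(=O)O
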